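## Analysis of the target

The target is a eudesmane-type trans-decalin (ring A = C1–C5 and C10, ring B = C5–C10) whose C1 is bonded to an exocyclic benzylic carbon, C9′, which also carries an isobutyl group and a 2,4,6-trihydroxy-3,5-diformylphenyl ring (C1′–C6′, with C1′ on C9′). There are six stereocentres: C1 (R), C4 (R), C5 (S), C7 (S), C10 (R) and C9′ (S). On the decalin, C5–H is anti to the C10 methyl group; the C1 side chain and the C7 2-hydroxypropan-2-yl group (carbinol carbon C11) are equatorial and lie on the face of that methyl group; the C4 hydroxyl is axial and 1,3-syn to it. C9′ lies outside the rings, so ring conformation cannot set it. The sensitive groups are the two tertiary alcohols at C4 and C11, which ionise or eliminate under Brønsted or Lewis acids, and the diformylphloroglucinol, an electron-rich chelating vinylogous acid that tolerates neither oxidants nor strong hydride donors. The hard part is C9′: it sits between the neopentyl-like C1 and a hexasubstituted arene, so an aryl–C9′ bond made by substitution or Friedel–Crafts chemistry would be slow and would endanger both the configuration and the tertiary alcohols, and the three phenols and two aldehydes would still have to be unveiled without acid. The strategy rests on the arene pattern: C1′ lies between the oxygenated carbons C2′ and C6′, the third oxygen is at C4′, and C3′ and C5′ carry the formyl groups. This is the pattern formed when the two carbons of a siloxyalkyne (C1′, C6′) are joined to the four carbons of a 3-alkoxycyclobutenone (C2′–C5′), so the ring can be grown last from an alkyne on a C9′ already fixed by enolate alkylation.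

## Retrosynthetic reasoning

**C4′–O benzyl bond (36 from 35).** The last bond cut is the O–benzyl bond at C4′. A benzyl ether is chosen for this oxygen because hydrogenolysis is neutral; an O-alkyl group that needed a boron or aluminium halide for its removal would not be compatible with the tertiary alcohols at C4 and C11.

**C3′–CHO and C5′–CHO (35 from 33, 33 from 32).** The two formyl carbons are removed next. In 33 each free phenol (C2′–OH, C6′–OH) has exactly one open ortho carbon, C3′ or C5′, so a phenoxide-directed formylation can only go where the target needs it, under basic conditions. 33 comes from 32 by removal of all three silyl groups with fluoride.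

**The arene (32 from 26 and 28).** The bonds C1′–C2′, C5′–C6′ and C2′–C3′ are cut, which takes the ring apart into siloxyalkyne 26 (C1′, C6′) and cyclobutenone 28 (C2′–C5′). Cutting here, and not at C9′–C1′, means that no bond to the crowded C9′ is made after its configuration is set. It also delivers the three oxygens already differentiated (free OH, O–Si, O–benzyl). The forward reaction has to join the alkyne carbon that bears C9′ to the ketene carbonyl carbon, and not the reverse.

**The ynol ether (26 from 23, 23 from 22).** The C6′–O bond is cut to terminal alkyne 23, and C6′ itself is cut off to give aldehyde 22. Oxidation at the far end of the acetylide is chosen because it happens two atoms away from the hindered C9′; building the ynolate by addition to a C9′ ester would have to take place next to it.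

**C9′–CH2 of the isobutyl group (22 from 21, 20, 19; 19 from 16 and 17).** The aldehyde goes back through alcohol 21 to imide 20 and its unsaturated precursor 19, and the C9′–CH2 bond is cut to imide 16 and allylic bromide 17. This is the one place where C9′ can be set with reagent control: an oxazolidinone enolate alkylation tolerates the bulky C1 substituent because the electrophile is small and reactive.

**C–O bonds at C4 and C11 (16 from 14, 13, 12; 12 from 10).** Imide 16 comes from acid 14 and its ester 13, and the silyl ethers come from diol 12. Both tertiary C–O bonds are cut together back to the diene ester 10, so one Markovnikov hydration makes both alcohols and one silylation protects both.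

**C1–C9′ (10 from 7).** The C9′ methylene is excised to give ester 7. A one-carbon ester homologation is preferred to a longer reduction–olefination–oxidation sequence.

**Both rings (7 from 6).** C5–C10 and C1–C2 are cut, which opens ring A and ring B at once to the acyclic tetraene ester 6. These two bonds are chosen because the intramolecular Diels–Alder reaction that forms them sets C1, C5 and C10 relative to C7 and leaves the C3=C4 alkene exactly where the C4 hydroxyl has to be introduced.

**Three C=C bonds and the ring of the terpene (6 from 5, 4, 3; 3 from 1).** The dienophile C10=C1, the terminal C2=C3 and the C4=C5 alkene are cut in turn back to keto aldehyde 3. Compound 3 is the ring-opened form of 1, in which the only stereocentre, the future C7, is bought.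

**The four-carbon partner (28 from 27).** The O–benzyl bond of 28 is cut to dione 27.

## Alternatives that were turned down

**Alternative 1: radical bicyclisation of an acyclic chain.**
- Disconnection: C4–C5 and C9–C10, so that both rings come from methyl (2R,3E)-2-[3-(tert-butyldimethylsilyloxy)but-3-en-1-yl]-3-methyl-6-oxoocta-3,7-dienoate (A1).
- Forward key step: an iron hydride made with a silane transfers a hydrogen atom to the enol ether terminus of A1. The C4 α-silyloxy radical adds 6-endo to C5, and the C10 radical then adds 6-endo to the vinyl ketone, giving decalone A2.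
- For it: two rings, the quaternary C10 and the oxygenated C4 in one step from a simple chain. On step count to a bicyclic core it is stronger than the chosen route, which needs five steps to its decalin.
- Against it: ring B arrives only as a C7 ketone, so the hydroxyisopropyl group and the C7 configuration must be added afterwards. The C1 ester of A2 is axial and must be epimerised. The only stereocentre in A1 is the enolisable C1, so absolute control of C4, C5 and C10 depends on a labile centre. The 6-endo mode at both radical steps and the axial silyloxy group at C4 rest on subtle conformational preferences. It also leaves C9′ and the arene unsolved.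
- Comparison: the chosen route takes C7 with its side chain from the chiral pool, and the geometry of its cycloaddition sets the equatorial C1 group directly. A2 could in principle feed the same end game, so this alternative competes only with the first third of the route.

**Alternative 2: carvone as ring A, Robinson annulation for ring B.**
- Disconnection: C9–C10 and C5–C6, back to (5S,6R)-6-methylcarvone (A3) and methyl vinyl ketone (A4).
- Forward key step: the kinetic α′-enolate of A3 adds to A4 trans to the isopropenyl group, and aldol condensation closes ring B to the linear dienone A5.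
- For it: a cheap chiral-pool start, with C1 and C10 set within two or three steps. Up to the bicycle it is as short as, or shorter than, the chosen route.
- Against it: A5 lacks C4, C5 and C7 as stereocentres and has the wrong oxidation pattern. The C7 carbonyl, the C5=C6 bond and the C3=C4 bond would each have to be converted under substrate control while conjugated with one another. The isopropenyl carbon on C1 would have to become C9′, bearing isobutyl and aryl, without any handle for reagent control.
- Comparison: the chosen strategy sets C9′ by auxiliary-controlled alkylation and never makes a bond to it afterwards; that is the point on which A5 is weakest.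

**Alternative 3: carbene-catalysed Stetter desymmetrisation.**
- Disconnection: C4–C5 of ring A, with the arene and C9′ already in place, back to the cyclohexadienone aldehyde A6.
- Forward key step: an N-heterocyclic carbene turns the C4 aldehyde of A6 into an acyl anion equivalent, which adds to one of the two enone β-carbons (C5). This closes ring A and fixes C10, giving A7.
- For it: it is convergent and catalytic, and no late arene construction is needed. The C4 ketone of A7 is well placed, because equatorial addition of a methyl nucleophile would give the axial C4 hydroxyl of the target. On convergence it is stronger than the chosen route.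
- Against it: the arene is carried as a tri-O-methyl ether, whose cleavage needs strong Lewis acids or hot thiolate in the presence of two tertiary alcohols. Both formyl groups would still have to be forced onto a hexasubstituted ring. A6 itself requires C1 and the aryl-bearing C9′ to be set next to a carbon that is not yet stereogenic. The intramolecular conjugate addition is kinetically cis-selective, so the trans fusion would depend on epimerisation at C5. The C7 enone still has to be turned into the hydroxyisopropyl stereocentre.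
- Comparison: the chosen strategy gives a longer linear sequence, but it builds the arene under neutral conditions with its three oxygens differentiated and removable without acid.

Key step: step 18

**Remarks on the chemistry (assumptions)**
- The stereocentre of (S)-(−)-limonene maps onto C7 (S) of the target when its methyl-bearing ring carbon becomes C10 and its olefinic CH becomes C5.
- Cyclobutane-1,3-dione (27) is taken as commercially available.
- Short forms used in names: DecTES = (1R,4R,4aS,6S,8aR)-4,8a-dimethyl-4-(triethylsilyloxy)-6-[2-(triethylsilyloxy)propan-2-yl]decahydronaphthalen-1-yl; DecOH = (1R,4R,4aS,6S,8aR)-4-hydroxy-6-(2-hydroxypropan-2-yl)-4,8a-dimethyldecahydronaphthalen-1-yl. Decalin positions 1, 4, 4a, 6 and 8a are C1, C4, C5, C7 and C10.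

## Route

Step 1
Reactants: 1 (S)-(−)-limonene
Product: 3 (3S)-6-oxo-3-(prop-1-en-2-yl)heptanal, via ring ozonide 2 (not isolated)
Conditions: O3 (about 1 equiv, Sudan Red 7B end point), CH2Cl2, −78 °C; then PPh3, −78 °C → rt
Reagents that add atoms: ozone, [O-][O+]=O
Why: Ozonolysis; ozone attacks the electron-rich trisubstituted ring alkene much faster than the 1,1-disubstituted isopropenyl group, so one equivalent at low temperature should cleave only the ring, and reduction of ozonide 2 gives the keto aldehyde with the future C7 centre untouched.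

Step 2
Reactants: 3 (3S)-6-oxo-3-(prop-1-en-2-yl)heptanal
Product: 4 (2E,5S)-2-methyl-8-oxo-5-(prop-1-en-2-yl)non-2-enal
Conditions: Ph3P=C(CH3)CHO, toluene, 90 °C
Reagents that add atoms: 2-(triphenylphosphoranylidene)propanal, CC(C=O)=P(c1ccccc1)(c1ccccc1)c1ccccc1
Why: Wittig reaction with a stabilised ylide, which reacts with the aldehyde but not with the methyl ketone and should give the (E)-2-methylenal, placing the chain trans to the future vinyl group as the diene requires.

Step 3
Reactants: 4 (2E,5S)-2-methyl-8-oxo-5-(prop-1-en-2-yl)non-2-enal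
Product: 5 (5S,7E)-8-methyl-5-(prop-1-en-2-yl)deca-7,9-dien-2-one
Conditions: Ph3PCH3Br, KN(SiMe3)2, THF, −78 → −20 °C (1.05 equiv of ylide)
Reagents that add atoms: methyltriphenylphosphonium bromide, C[P+](c1ccccc1)(c1ccccc1)c1ccccc1.[Br-]
Why: Wittig methylenation; at low temperature the non-stabilised ylide should consume the aldehyde well before it touches the methyl ketone, which completes the 2-methyl-1,3-diene.

Step 4
Reactants: 5 (5S,7E)-8-methyl-5-(prop-1-en-2-yl)deca-7,9-dien-2-one
Product: 6 ethyl (2E,6S,8E)-3,9-dimethyl-6-(prop-1-en-2-yl)undeca-2,8,10-trienoate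
Conditions: (EtO)2P(O)CH2CO2Et, NaH, THF, 0 → 65 °C
Reagents that add atoms: triethyl phosphonoacetate, CCOC(=O)CP(=O)(OCC)OCC
Why: Horner–Wadsworth–Emmons olefination of the methyl ketone, which should favour the (E)-β-methyl enoate with the ester trans to the longer chain; the minor (Z)-isomer is to be removed by chromatography, because only the E-dienophile places the ester cis to the C10 methyl group.

Step 5
Reactants: 6 ethyl (2E,6S,8E)-3,9-dimethyl-6-(prop-1-en-2-yl)undeca-2,8,10-trienoate
Product: 7 ethyl (1S,4aR,6S,8aS)-4,8a-dimethyl-6-(prop-1-en-2-yl)-1,2,4a,5,6,7,8,8a-octahydronaphthalene-1-carboxylate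
Conditions: toluene (0.01 M), BHT (cat.), 180 °C, sealed vessel
Reagents that add atoms: none
Why: Thermal type 1 intramolecular Diels–Alder reaction of a 2,8,10-trienoate: the diene C2=C3–C4=C5 and the dienophile C10=C1 meet through a chair-like four-carbon tether with the C7 isopropenyl group equatorial, forming C5–C10 and C1–C2. The ester-endo transition state should give the trans ring fusion, the E-dienophile places the ester cis to the C10 methyl group, and C7 thereby fixes C1, C5 and C10 in the absolute sense of the target.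

Step 6
Reactants: 7 ethyl (1S,4aR,6S,8aS)-4,8a-dimethyl-6-(prop-1-en-2-yl)-1,2,4a,5,6,7,8,8a-octahydronaphthalene-1-carboxylate
Product: 10 ethyl 2-[(1R,4aR,6S,8aR)-4,8a-dimethyl-6-(prop-1-en-2-yl)-1,2,4a,5,6,7,8,8a-octahydronaphthalen-1-yl]acetate, via dibromo enolate 8 (not isolated), via lithium ynolate 9 (not isolated)
Conditions: CH2Br2, lithium 2,2,6,6-tetramethylpiperidide (LiTMP), THF, −78 °C; LiN(SiMe3)2, −78 → −20 °C; n-BuLi, −78 °C → rt; then HCl/EtOH, 0 °C
Reagents that add atoms: dibromomethane, BrCBr; ethanol, CCO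
Why: Kowalski ester homologation: dibromomethyllithium adds to the ester, enolate 8 undergoes bromine–lithium exchange and 1,2-shift of C1 with retention to ynolate 9, and acidic ethanol traps it as the homologous ester. The inserted carbon is C9′.

Step 7
Reactants: 10 ethyl 2-[(1R,4aR,6S,8aR)-4,8a-dimethyl-6-(prop-1-en-2-yl)-1,2,4a,5,6,7,8,8a-octahydronaphthalen-1-yl]acetate
Product: 12 ethyl 2-(DecOH)acetate, via bis-organomercurial 11 (not isolated)
Conditions: Hg(OAc)2 (2.5 equiv), THF/H2O, rt; then NaBH4, aq NaOH, 0 °C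
Reagents that add atoms: water, O
Why: Oxymercuration–demercuration hydrates both alkenes in the Markovnikov sense (C11–OH and C4–OH). At the ring alkene the mercurinium ion should form on the face away from the axial C10 methyl group and water should open it at the tertiary C4 trans-diaxially (Fürst–Plattner rule), placing the C4 hydroxyl axial and syn to that methyl group; NaBH4 then replaces mercury by hydrogen.

Step 8
Reactants: 12 ethyl 2-(DecOH)acetate
Product: 13 ethyl 2-(DecTES)acetate
Conditions: Et3SiOTf (3 equiv), 2,6-lutidine, CH2Cl2, 0 °C → rt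
Reagents that add atoms: triethylsilyl trifluoromethanesulfonate, CC[Si](CC)(CC)OS(=O)(=O)C(F)(F)F
Why: Silylation of tertiary alcohols with a silyl triflate and a hindered pyridine base; both hydroxyls are masked so that they interfere neither with the enolate chemistry nor with the ketenes of the key step.

Step 9
Reactants: 13 ethyl 2-(DecTES)acetate
Product: 14 2-(DecTES)acetic acid
Conditions: LiOH, THF/MeOH/H2O, 40 °C; then dilute HCl to pH 4, 0 °C
Reagents that add atoms: lithium hydroxide, [Li+].[OH-]
Why: Saponification of an unhindered ester; tertiary triethylsilyl ethers tolerate hydroxide and the brief cold acidification.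

Step 10
Reactants: 14 2-(DecTES)acetic acid
Product: 16 (4S)-4-benzyl-3-[2-(DecTES)acetyl]-1,3-oxazolidin-2-one, via mixed anhydride 15 (not isolated)
Conditions: t-BuCOCl, Et3N, THF, −20 °C; then (S)-4-benzyl-1,3-oxazolidin-2-one, LiCl, −20 °C → rt
Reagents that add atoms: (S)-4-benzyl-1,3-oxazolidin-2-one, O=C1N[C@@H](Cc2ccccc2)CO1
Why: N-Acylation of the oxazolidinone through the mixed pivalic anhydride; the nucleophile attacks the less hindered carbonyl of 15.

Step 11
Reactants: 16 (4S)-4-benzyl-3-[2-(DecTES)acetyl]-1,3-oxazolidin-2-one; 17 3-bromo-2-methylprop-1-ene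
Product: 19 (4S)-4-benzyl-3-[(2S)-2-(DecTES)-4-methylpent-4-enoyl]-1,3-oxazolidin-2-one, via sodium enolate 18 (not isolated)
Conditions: NaN(SiMe3)2, THF, −78 °C; then 17 (4 equiv), −78 → −40 °C
Reagents that add atoms: none
Why: Evans asymmetric alkylation: the chelated (Z)-sodium enolate 18 is attacked by the allylic bromide on the face opposite the benzyl group of the (S)-auxiliary, which sets C9′ as (S). Reagent control is expected to override the bias of the neighbouring C1 centre.

Step 12
Reactants: 19 (4S)-4-benzyl-3-[(2S)-2-(DecTES)-4-methylpent-4-enoyl]-1,3-oxazolidin-2-one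
Product: 20 (4S)-4-benzyl-3-[(2S)-2-(DecTES)-4-methylpentanoyl]-1,3-oxazolidin-2-one
Conditions: H2 (1 atm), Pd/C, EtOAc, rt
Reagents that add atoms: none
Why: Heterogeneous hydrogenation of the 1,1-disubstituted alkene to the isobutyl group; the C-benzyl group of the auxiliary and the silyl ethers are inert in ethyl acetate.

Step 13
Reactants: 20 (4S)-4-benzyl-3-[(2S)-2-(DecTES)-4-methylpentanoyl]-1,3-oxazolidin-2-one
Product: 21 (2S)-2-(DecTES)-4-methylpentan-1-ol
Conditions: LiBH4, H2O (1 equiv), Et2O, 0 °C
Reagents that add atoms: none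
Why: Reductive removal of the auxiliary by hydride attack at the exocyclic carbonyl; C9′ is not enolised, and the oxazolidinone is recovered.

Step 14
Reactants: 21 (2S)-2-(DecTES)-4-methylpentan-1-ol
Product: 22 (2S)-2-(DecTES)-4-methylpentanal
Conditions: Dess–Martin periodinane, NaHCO3, CH2Cl2, 0 °C → rt
Reagents that add atoms: none
Why: Dess–Martin oxidation under buffered, non-basic conditions gives the α-branched aldehyde without enolisation at C9′.

Step 15
Reactants: 22 (2S)-2-(DecTES)-4-methylpentanal
Product: 23 (1R,4R,4aS,6S,8aR)-4,8a-dimethyl-1-[(3S)-5-methylhex-1-yn-3-yl]-4-(triethylsilyloxy)-6-[2-(triethylsilyloxy)propan-2-yl]decahydronaphthalene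
Conditions: dimethyl (1-diazo-2-oxopropyl)phosphonate, K2CO3, MeOH/THF, 0 °C → rt
Reagents that add atoms: dimethyl (1-diazo-2-oxopropyl)phosphonate, CC(=O)C(=[N+]=[N-])P(=O)(OC)OC
Why: Ohira–Bestmann (Seyferth–Gilbert) homologation: the aldehyde carbon becomes C1′ and the reagent carbon C6′. The mild carbonate base and the hindered α-position should preserve C9′.

Step 16
Reactants: 23 (1R,4R,4aS,6S,8aR)-4,8a-dimethyl-1-[(3S)-5-methylhex-1-yn-3-yl]-4-(triethylsilyloxy)-6-[2-(triethylsilyloxy)propan-2-yl]decahydronaphthalene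
Product: 26 {[(3S)-3-(DecTES)-5-methylhex-1-yn-1-yl]oxy}triisopropylsilane, via lithium acetylide 24 (not isolated), via lithium ynolate 25 (not isolated)
Conditions: LiN(SiMe3)2, THF, −78 °C; t-BuOOLi (from t-BuOOH and LiN(SiMe3)2), −78 → 0 °C; then i-Pr3SiOTf, −78 → 0 °C
Reagents that add atoms: tert-butyl hydroperoxide, CC(C)(C)OO; triisopropylsilyl trifluoromethanesulfonate, CC(C)[Si](C(C)C)(C(C)C)OS(=O)(=O)C(F)(F)F
Why: Julia ynolate synthesis: acetylide 24 takes an electrophilic oxygen from lithium tert-butyl peroxide to give ynolate 25, and the bulky silyl triflate silylates it on oxygen. The oxidation takes place two atoms away from the crowded C9′.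

Step 17
Reactants: 27 cyclobutane-1,3-dione
Product: 28 3-(benzyloxy)cyclobut-2-en-1-one
Conditions: BnOH, PPh3, DIAD, THF, 0 °C → rt
Reagents that add atoms: benzyl alcohol, OCc1ccccc1
Why: Mitsunobu O-alkylation of the enol form of the dione, a strong vinylogous acid, which gives the vinylogous ester under neutral conditions that spare the strained ring.

Step 18
Reactants: 26 {[(3S)-3-(DecTES)-5-methylhex-1-yn-1-yl]oxy}triisopropylsilane; 28 3-(benzyloxy)cyclobut-2-en-1-one
Product: 32 5-(benzyloxy)-2-[(1S)-1-(DecTES)-3-methylbutyl]-3-(triisopropylsilyloxy)phenol, via vinylketene 29 (not isolated), via vinylcyclobutenone 30 (not isolated), via dienylketene 31 (not isolated)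
Conditions: 28 (1.5 equiv), toluene, 110 °C, sealed vessel
Reagents that add atoms: none
Why: Heating opens 28 by 4π electrocyclic ring opening to the (benzyloxyvinyl)ketene 29. The polarised siloxyalkyne 26 adds to the ketene C=C in a regioselective (2+2) cycloaddition: its nucleophilic carbon, the one bearing C9′, bonds to the ketene carbonyl carbon (C1′–C2′) and its oxygen-bearing carbon to the ketene α-carbon (C5′–C6′), giving vinylcyclobutenone 30. A second 4π opening gives dienylketene 31, whose 6π electrocyclic (disrotatory) closure forms C2′–C3′ and with it the six-membered ring; tautomerisation of the cyclohexadienone gives phenol 32. The closest known reaction type is the Danheiser benzannulation of cyclobutenones with siloxyalkynes; the 3-alkoxy group on the cyclobutenone is the less usual element. No stereocentre is formed, since the sp3 ring carbon of 30 is lost on aromatisation. The selectivity needed is the regiochemistry of the ketene–alkyne step, which the oxygen-polarised alkyne secures, so that C1′ ends between two oxygenated carbons and the unsubstituted ring carbons are C3′ and C5′. Both tertiary alcohols are silylated, so no hydroxyl competes for the ketenes, and the neutral conditions leave the non-acidic C9′–H centre untouched.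

Step 19
Reactants: 32 5-(benzyloxy)-2-[(1S)-1-(DecTES)-3-methylbutyl]-3-(triisopropylsilyloxy)phenol
Product: 33 5-(benzyloxy)-2-[(1S)-1-(DecOH)-3-methylbutyl]benzene-1,3-diol
Conditions: Bu4NF (excess), THF, 0 → 45 °C; aq NH4Cl
Reagents that add atoms: none
Why: Fluoride desilylation removes the aryl silyl ether quickly and the two tertiary triethylsilyl ethers on warming; the medium is basic, so the tertiary alcohols are not put at risk.

Step 20
Reactants: 33 5-(benzyloxy)-2-[(1S)-1-(DecOH)-3-methylbutyl]benzene-1,3-diol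
Product: 35 2-(benzyloxy)-4,6-dihydroxy-5-[(1S)-1-(DecOH)-3-methylbutyl]benzene-1,3-dicarbaldehyde, via monoaldehyde 34 (not isolated)
Conditions: MgCl2 (anhydrous), Et3N, (CH2O)n (excess), MeCN, reflux; then cold 0.5 M HCl
Reagents that add atoms: paraformaldehyde (as formaldehyde), C=O
Why: Casnati–Skattebøl ortho-formylation carried out twice: each magnesium phenoxide delivers formaldehyde to its single open ortho carbon (C3′, then C5′), and a second formaldehyde accepts hydride from the hydroxymethyl intermediate. The O-benzyl group keeps the ring from reacting as a free phloroglucinol, and the conditions are basic.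

Step 21
Reactants: 35 2-(benzyloxy)-4,6-dihydroxy-5-[(1S)-1-(DecOH)-3-methylbutyl]benzene-1,3-dicarbaldehyde
Product: 36 2,4,6-trihydroxy-5-[(1S)-1-(DecOH)-3-methylbutyl]benzene-1,3-dicarbaldehyde (target)
Conditions: H2 (1 atm), Pd/C, EtOAc, rt, stopped at consumption of 35
Reagents that add atoms: none
Why: Hydrogenolysis of the aryl benzyl ether, which should be faster than reduction of the two strongly chelated, electron-rich aryl aldehydes; the neutral conditions leave both tertiary alcohols untouched.

## Compound list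

1 | (S)-(−)-limonene, (4S)-1-methyl-4-(prop-1-en-2-yl)cyclohex-1-ene | CC1=CC[C@@H](C(C)=C)CC1 | starting material
2 | ring ozonide of 1, 1-methyl-4-(prop-1-en-2-yl)-7,8,9-trioxabicyclo[4.2.1]nonane (C4 as in 1, acetal carbons as a mixture) | CC12CC[C@H](C(C)=C)CC(O1)OO2 | intermediate
3 | (3S)-6-oxo-3-(prop-1-en-2-yl)heptanal | O=CC[C@@H](C(C)=C)CCC(C)=O | intermediate
4 | (2E,5S)-2-methyl-8-oxo-5-(prop-1-en-2-yl)non-2-enal | O=C/C(C)=C/C[C@@H](C(C)=C)CCC(C)=O | intermediate
5 | (5S,7E)-8-methyl-5-(prop-1-en-2-yl)deca-7,9-dien-2-one | C=C/C(C)=C/C[C@@H](C(C)=C)CCC(C)=O | intermediate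
6 | ethyl (2E,6S,8E)-3,9-dimethyl-6-(prop-1-en-2-yl)undeca-2,8,10-trienoate | C=C/C(C)=C/C[C@@H](C(C)=C)CC/C(C)=C/C(=O)OCC | intermediate
7 | ethyl (1S,4aR,6S,8aS)-4,8a-dimethyl-6-(prop-1-en-2-yl)-1,2,4a,5,6,7,8,8a-octahydronaphthalene-1-carboxylate (trans-fused; ester, C8a methyl and isopropenyl on one face) | CCOC(=O)[C@H]1CC=C(C)[C@H]2C[C@@H](C(C)=C)CC[C@]12C | intermediate
8 | lithium 2,2-dibromo-1-[(1S,4aR,6S,8aS)-4,8a-dimethyl-6-(prop-1-en-2-yl)-1,2,4a,5,6,7,8,8a-octahydronaphthalen-1-yl]ethen-1-olate | [Li+].[O-]C(=C(Br)Br)[C@H]1CC=C(C)[C@H]2C[C@@H](C(C)=C)CC[C@]12C | intermediate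
9 | lithium 2-[(1S,4aR,6S,8aS)-4,8a-dimethyl-6-(prop-1-en-2-yl)-1,2,4a,5,6,7,8,8a-octahydronaphthalen-1-yl]ethyn-1-olate | [Li+].[O-]C#C[C@H]1CC=C(C)[C@H]2C[C@@H](C(C)=C)CC[C@]12C | intermediate
10 | ethyl 2-[(1R,4aR,6S,8aR)-4,8a-dimethyl-6-(prop-1-en-2-yl)-1,2,4a,5,6,7,8,8a-octahydronaphthalen-1-yl]acetate | CCOC(=O)C[C@H]1CC=C(C)[C@H]2C[C@@H](C(C)=C)CC[C@]12C | intermediate
11 | bis(acetoxymercurio) adduct of 10: ethyl 2-[3-(acetoxymercurio)-6-[1-(acetoxymercurio)-2-hydroxypropan-2-yl]-4-hydroxy-4,8a-dimethyldecahydronaphthalen-1-yl]acetate (ring centres as in 12, C3–Hg trans to the C4 hydroxyl) | CCOC(=O)C[C@H]1C[C@H]([Hg]OC(C)=O)[C@@](C)(O)[C@H]2C[C@@H](C(C)(C[Hg]OC(C)=O)O)CC[C@]12C | intermediate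
12 | ethyl 2-[(1R,4R,4aS,6S,8aR)-4-hydroxy-6-(2-hydroxypropan-2-yl)-4,8a-dimethyldecahydronaphthalen-1-yl]acetate | CCOC(=O)C[C@H]1CC[C@@](C)(O)[C@H]2C[C@@H](C(C)(C)O)CC[C@]12C | intermediate
13 | ethyl 2-[(1R,4R,4aS,6S,8aR)-4,8a-dimethyl-4-(triethylsilyloxy)-6-[2-(triethylsilyloxy)propan-2-yl]decahydronaphthalen-1-yl]acetate | CCOC(=O)C[C@H]1CC[C@@](C)(O[Si](CC)(CC)CC)[C@H]2C[C@@H](C(C)(C)O[Si](CC)(CC)CC)CC[C@]12C | intermediate
14 | 2-[(1R,4R,4aS,6S,8aR)-4,8a-dimethyl-4-(triethylsilyloxy)-6-[2-(triethylsilyloxy)propan-2-yl]decahydronaphthalen-1-yl]acetic acid | OC(=O)C[C@H]1CC[C@@](C)(O[Si](CC)(CC)CC)[C@H]2C[C@@H](C(C)(C)O[Si](CC)(CC)CC)CC[C@]12C | intermediate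
15 | mixed anhydride of 14 with pivalic acid | CC(C)(C)C(=O)OC(=O)C[C@H]1CC[C@@](C)(O[Si](CC)(CC)CC)[C@H]2C[C@@H](C(C)(C)O[Si](CC)(CC)CC)CC[C@]12C | intermediate
16 | (4S)-4-benzyl-3-[2-(DecTES)acetyl]-1,3-oxazolidin-2-one | O=C(C[C@H]1CC[C@@](C)(O[Si](CC)(CC)CC)[C@H]2C[C@@H](C(C)(C)O[Si](CC)(CC)CC)CC[C@]12C)N1[C@@H](Cc2ccccc2)COC1=O | intermediate
17 | 3-bromo-2-methylprop-1-ene | CC(=C)CBr | starting material
18 | sodium (Z)-enolate of 16 | [Na+].[O-]/C(=C\[C@H]1CC[C@@](C)(O[Si](CC)(CC)CC)[C@H]2C[C@@H](C(C)(C)O[Si](CC)(CC)CC)CC[C@]12C)N1[C@@H](Cc2ccccc2)COC1=O | intermediate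
19 | (4S)-4-benzyl-3-[(2S)-2-(DecTES)-4-methylpent-4-enoyl]-1,3-oxazolidin-2-one | CC(=C)C[C@H](C(=O)N1[C@@H](Cc2ccccc2)COC1=O)[C@H]1CC[C@@](C)(O[Si](CC)(CC)CC)[C@H]2C[C@@H](C(C)(C)O[Si](CC)(CC)CC)CC[C@]12C | intermediate
20 | (4S)-4-benzyl-3-[(2S)-2-(DecTES)-4-methylpentanoyl]-1,3-oxazolidin-2-one | CC(C)C[C@H](C(=O)N1[C@@H](Cc2ccccc2)COC1=O)[C@H]1CC[C@@](C)(O[Si](CC)(CC)CC)[C@H]2C[C@@H](C(C)(C)O[Si](CC)(CC)CC)CC[C@]12C | intermediate
21 | (2S)-2-(DecTES)-4-methylpentan-1-ol | CC(C)C[C@H](CO)[C@H]1CC[C@@](C)(O[Si](CC)(CC)CC)[C@H]2C[C@@H](C(C)(C)O[Si](CC)(CC)CC)CC[C@]12C | intermediate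
22 | (2S)-2-(DecTES)-4-methylpentanal | CC(C)C[C@H](C=O)[C@H]1CC[C@@](C)(O[Si](CC)(CC)CC)[C@H]2C[C@@H](C(C)(C)O[Si](CC)(CC)CC)CC[C@]12C | intermediate
23 | (1R,4R,4aS,6S,8aR)-4,8a-dimethyl-1-[(3S)-5-methylhex-1-yn-3-yl]-4-(triethylsilyloxy)-6-[2-(triethylsilyloxy)propan-2-yl]decahydronaphthalene | CC(C)C[C@H](C#C)[C@H]1CC[C@@](C)(O[Si](CC)(CC)CC)[C@H]2C[C@@H](C(C)(C)O[Si](CC)(CC)CC)CC[C@]12C | intermediate
24 | lithium acetylide of 23 | CC(C)C[C@H](C#C[Li])[C@H]1CC[C@@](C)(O[Si](CC)(CC)CC)[C@H]2C[C@@H](C(C)(C)O[Si](CC)(CC)CC)CC[C@]12C | intermediate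
25 | lithium (3S)-3-(DecTES)-5-methylhex-1-yn-1-olate | [Li+].CC(C)C[C@H](C#C[O-])[C@H]1CC[C@@](C)(O[Si](CC)(CC)CC)[C@H]2C[C@@H](C(C)(C)O[Si](CC)(CC)CC)CC[C@]12C | intermediate
26 | {[(3S)-3-(DecTES)-5-methylhex-1-yn-1-yl]oxy}triisopropylsilane | CC(C)C[C@H](C#CO[Si](C(C)C)(C(C)C)C(C)C)[C@H]1CC[C@@](C)(O[Si](CC)(CC)CC)[C@H]2C[C@@H](C(C)(C)O[Si](CC)(CC)CC)CC[C@]12C | intermediate
27 | cyclobutane-1,3-dione | O=C1CC(=O)C1 | starting material
28 | 3-(benzyloxy)cyclobut-2-en-1-one | O=C1C=C(OCc2ccccc2)C1 | intermediate
29 | 3-(benzyloxy)buta-1,3-dien-1-one | O=C=CC(=C)OCc1ccccc1 | intermediate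
30 | 4-[1-(benzyloxy)ethenyl]-2-[(1S)-1-(DecTES)-3-methylbutyl]-3-(triisopropylsilyloxy)cyclobut-2-en-1-one (ring C4 as a mixture) | CC(C)C[C@H](C1=C(O[Si](C(C)C)(C(C)C)C(C)C)C(C(=C)OCc2ccccc2)C1=O)[C@H]1CC[C@@](C)(O[Si](CC)(CC)CC)[C@H]2C[C@@H](C(C)(C)O[Si](CC)(CC)CC)CC[C@]12C | intermediate
31 | 5-(benzyloxy)-2-[(1S)-1-(DecTES)-3-methylbutyl]-3-(triisopropylsilyloxy)hexa-1,3,5-trien-1-one (ketene carbon and vinyl group cis on the central alkene) | CC(C)C[C@H](C(=C=O)/C(O[Si](C(C)C)(C(C)C)C(C)C)=C\C(=C)OCc2ccccc2)[C@H]1CC[C@@](C)(O[Si](CC)(CC)CC)[C@H]2C[C@@H](C(C)(C)O[Si](CC)(CC)CC)CC[C@]12C | intermediate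
32 | 5-(benzyloxy)-2-[(1S)-1-(DecTES)-3-methylbutyl]-3-(triisopropylsilyloxy)phenol | CC(C)C[C@H](c1c(O)cc(OCc2ccccc2)cc1O[Si](C(C)C)(C(C)C)C(C)C)[C@H]1CC[C@@](C)(O[Si](CC)(CC)CC)[C@H]2C[C@@H](C(C)(C)O[Si](CC)(CC)CC)CC[C@]12C | intermediate
33 | 5-(benzyloxy)-2-[(1S)-1-(DecOH)-3-methylbutyl]benzene-1,3-diol | CC(C)C[C@H](c1c(O)cc(OCc2ccccc2)cc1O)[C@H]1CC[C@@](C)(O)[C@H]2C[C@@H](C(C)(C)O)CC[C@]12C | intermediate
34 | 2-(benzyloxy)-4,6-dihydroxy-5-[(1S)-1-(DecOH)-3-methylbutyl]benzaldehyde | CC(C)C[C@H](c1c(O)c(C=O)c(OCc2ccccc2)cc1O)[C@H]1CC[C@@](C)(O)[C@H]2C[C@@H](C(C)(C)O)CC[C@]12C | intermediate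
35 | 2-(benzyloxy)-4,6-dihydroxy-5-[(1S)-1-(DecOH)-3-methylbutyl]benzene-1,3-dicarbaldehyde | CC(C)C[C@H](c1c(O)c(C=O)c(OCc2ccccc2)c(C=O)c1O)[C@H]1CC[C@@](C)(O)[C@H]2C[C@@H](C(C)(C)O)CC[C@]12C | intermediate
36 | 2,4,6-trihydroxy-5-{(1S)-1-[(1R,4R,4aS,6S,8aR)-4-hydroxy-6-(2-hydroxypropan-2-yl)-4,8a-dimethyldecahydronaphthalen-1-yl]-3-methylbutyl}benzene-1,3-dicarbaldehyde | CC(C)C[C@H](c1c(O)c(C=O)c(O)c(C=O)c1O)[C@H]1CC[C@@](C)(O)[C@H]2C[C@@H](C(C)(C)O)CC[C@]12C | target

## Step count and least certain steps

Total step count: 21. Longest linear sequence: 20 steps (steps 1–16 and 18–21, from 1); step 17 is a one-step branch.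

**Step 18 (key step).** The donor-substituted cyclobutenone 28 may open too slowly, so that 26 decays thermally before it is consumed. The (2+2) step may be retarded by the crowded C9′ next to the attacking alkyne carbon. The vinylketene may be intercepted by the phenol as it forms (O-acylation). Fallback, from 26 back to 32: the vinylketene 29 is generated at room temperature without any cyclobutenone. Commercial ethyl (E)-3-ethoxybut-2-enoate is exchanged with benzyl alcohol under acid catalysis to ethyl (E)-3-(benzyloxy)but-2-enoate F1. Saponification gives (E)-3-(benzyloxy)but-2-enoic acid F2, and oxalyl chloride gives (E)-3-(benzyloxy)but-2-enoyl chloride F3. Slow addition of F3 to 26 and Et3N (1,4-dehydrochlorination, then ketene–siloxyalkyne (2+2) cycloaddition) should give 30, which is then warmed to pass through 31 to 32.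

**Step 5.** The preference for the ester-endo, trans-fused transition state under purely thermal conditions may be modest, and the equatorial preference of the C7 group in the tether is the only source of facial control; the result would be loss of material to cis-fused and C7-mismatched diastereomers. Fallback, from 6 back to 7: saponification gives (2E,6S,8E)-3,9-dimethyl-6-(prop-1-en-2-yl)undeca-2,8,10-trienoic acid F4. Acylation (t-BuCOCl, Et3N; 1,3-oxazolidin-2-one, LiCl) gives 3-[(2E,6S,8E)-3,9-dimethyl-6-(prop-1-en-2-yl)undeca-2,8,10-trienoyl]-1,3-oxazolidin-2-one F5. Me2AlCl-promoted cycloaddition of the chelated imide at low temperature, where the endo mode is strongly favoured, gives 3-{[(1S,4aR,6S,8aS)-4,8a-dimethyl-6-(prop-1-en-2-yl)-1,2,4a,5,6,7,8,8a-octahydronaphthalen-1-yl]carbonyl}-1,3-oxazolidin-2-one F6. Ethanolysis with EtOMgBr returns 7.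

**Step 20.** The second formylation may stall on the deactivated monoaldehyde 34, or the hydroxymethyl intermediates may be captured by another electron-rich ring (diarylmethane formation). Fallback, from 32 back to 35, by halogen–metal exchange:
- Dibromination of 32 with N-bromosuccinimide gives 5-(benzyloxy)-4,6-dibromo-2-[(1S)-1-(DecTES)-3-methylbutyl]-3-(triisopropylsilyloxy)phenol F11.
- Silylation with i-Pr3SiOTf and 2,6-lutidine gives {[5-(benzyloxy)-4,6-dibromo-2-[(1S)-1-(DecTES)-3-methylbutyl]-1,3-phenylene]bis(oxy)}bis(triisopropylsilane) F12.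
- Double bromine–lithium exchange with t-BuLi at −78 °C and quenching with N,N-dimethylformamide gives 2-(benzyloxy)-5-[(1S)-1-(DecTES)-3-methylbutyl]-4,6-bis(triisopropylsilyloxy)benzene-1,3-dicarbaldehyde F13.
- Bu4NF removes all four silyl groups to give 35.

**Step 7.** Attack of water syn-axial to the C10 methyl group is hindered, so the hydration of the ring alkene may be slow or may lose facial and positional selectivity, while the side-chain alkene reacts normally. Fallback, from 10 back to 12: N-bromosuccinimide in aqueous acetone gives ethyl 2-[3-bromo-6-(1-bromo-2-hydroxypropan-2-yl)-4-hydroxy-4,8a-dimethyldecahydronaphthalen-1-yl]acetate F10 (bromonium ions opened by water at the tertiary carbons, trans-diaxially in the ring). Radical debromination with Bu3SnH and AIBN then gives 12.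

**Step 6.** Addition of dibromomethyllithium to the ester carbonyl next to the quaternary C10 may be slow, leading to incomplete conversion or decomposition of the carbenoid. Fallback, from 7 back to 10, by Arndt–Eistert homologation: saponification (KOH, aq EtOH, heat) gives (1S,4aR,6S,8aS)-4,8a-dimethyl-6-(prop-1-en-2-yl)-1,2,4a,5,6,7,8,8a-octahydronaphthalene-1-carboxylic acid F7. Oxalyl chloride gives its acid chloride F8. Diazomethane with Et3N gives 2-diazo-1-[(1S,4aR,6S,8aS)-4,8a-dimethyl-6-(prop-1-en-2-yl)-1,2,4a,5,6,7,8,8a-octahydronaphthalen-1-yl]ethan-1-one F9. Wolff rearrangement with AgO2CPh and Et3N in ethanol gives 10.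

**Step 21.** The formyl groups may be reduced further, to hydroxymethyl or methyl, before the benzyl ether is fully cleaved. Fallback, from 35 to 36: chelation-assisted debenzylation with MgBr2·OEt2 in benzene/ether, in which magnesium bridges a formyl oxygen and the ether oxygen and bromide removes the benzyl group. No hydrogen is involved and no new compound is made on the way.

## Further compounds

F1 | step 18 | ethyl (E)-3-(benzyloxy)but-2-enoate | CCOC(=O)/C=C(\C)OCc1ccccc1
F2 | step 18 | (E)-3-(benzyloxy)but-2-enoic acid | OC(=O)/C=C(\C)OCc1ccccc1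
F3 | step 18 | (E)-3-(benzyloxy)but-2-enoyl chloride | ClC(=O)/C=C(\C)OCc1ccccc1
F4 | step 5 | (2E,6S,8E)-3,9-dimethyl-6-(prop-1-en-2-yl)undeca-2,8,10-trienoic acid | C=C/C(C)=C/C[C@@H](C(C)=C)CC/C(C)=C/C(=O)O
F5 | step 5 | 3-[(2E,6S,8E)-3,9-dimethyl-6-(prop-1-en-2-yl)undeca-2,8,10-trienoyl]-1,3-oxazolidin-2-one | C=C/C(C)=C/C[C@@H](C(C)=C)CC/C(C)=C/C(=O)N1CCOC1=O
F6 | step 5 | 3-{[(1S,4aR,6S,8aS)-4,8a-dimethyl-6-(prop-1-en-2-yl)-1,2,4a,5,6,7,8,8a-octahydronaphthalen-1-yl]carbonyl}-1,3-oxazolidin-2-one | O=C([C@H]1CC=C(C)[C@H]2C[C@@H](C(C)=C)CC[C@]12C)N1CCOC1=O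
F7 | step 6 | (1S,4aR,6S,8aS)-4,8a-dimethyl-6-(prop-1-en-2-yl)-1,2,4a,5,6,7,8,8a-octahydronaphthalene-1-carboxylic acid | OC(=O)[C@H]1CC=C(C)[C@H]2C[C@@H](C(C)=C)CC[C@]12C
F8 | step 6 | (1S,4aR,6S,8aS)-4,8a-dimethyl-6-(prop-1-en-2-yl)-1,2,4a,5,6,7,8,8a-octahydronaphthalene-1-carbonyl chloride | ClC(=O)[C@H]1CC=C(C)[C@H]2C[C@@H](C(C)=C)CC[C@]12C
F9 | step 6 | 2-diazo-1-[(1S,4aR,6S,8aS)-4,8a-dimethyl-6-(prop-1-en-2-yl)-1,2,4a,5,6,7,8,8a-octahydronaphthalen-1-yl]ethan-1-one | [N-]=[N+]=CC(=O)[C@H]1CC=C(C)[C@H]2C[C@@H](C(C)=C)CC[C@]12C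
F10 | step 7 | ethyl 2-[3-bromo-6-(1-bromo-2-hydroxypropan-2-yl)-4-hydroxy-4,8a-dimethyldecahydronaphthalen-1-yl]acetate (ring centres as in 12, C3–Br trans to the C4 hydroxyl) | CCOC(=O)C[C@H]1C[C@H](Br)[C@@](C)(O)[C@H]2C[C@@H](C(C)(CBr)O)CC[C@]12C
F11 | step 20 | 5-(benzyloxy)-4,6-dibromo-2-[(1S)-1-(DecTES)-3-methylbutyl]-3-(triisopropylsilyloxy)phenol | CC(C)C[C@H](c1c(O)c(Br)c(OCc2ccccc2)c(Br)c1O[Si](C(C)C)(C(C)C)C(C)C)[C@H]1CC[C@@](C)(O[Si](CC)(CC)CC)[C@H]2C[C@@H](C(C)(C)O[Si](CC)(CC)CC)CC[C@]12C
F12 | step 20 | {[5-(benzyloxy)-4,6-dibromo-2-[(1S)-1-(DecTES)-3-methylbutyl]-1,3-phenylene]bis(oxy)}bis(triisopropylsilane) | CC(C)C[C@H](c1c(O[Si](C(C)C)(C(C)C)C(C)C)c(Br)c(OCc2ccccc2)c(Br)c1O[Si](C(C)C)(C(C)C)C(C)C)[C@H]1CC[C@@](C)(O[Si](CC)(CC)CC)[C@H]2C[C@@H](C(C)(C)O[Si](CC)(CC)CC)CC[C@]12C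
F13 | step 20 | 2-(benzyloxy)-5-[(1S)-1-(DecTES)-3-methylbutyl]-4,6-bis(triisopropylsilyloxy)benzene-1,3-dicarbaldehyde | CC(C)C[C@H](c1c(O[Si](C(C)C)(C(C)C)C(C)C)c(C=O)c(OCc2ccccc2)c(C=O)c1O[Si](C(C)C)(C(C)C)C(C)C)[C@H]1CC[C@@](C)(O[Si](CC)(CC)CC)[C@H]2C[C@@H](C(C)(C)O[Si](CC)(CC)CC)CC[C@]12C
F0 | step 21 | none | none
A1 | alternative 1 | methyl (2R,3E)-2-[3-(tert-butyldimethylsilyloxy)but-3-en-1-yl]-3-methyl-6-oxoocta-3,7-dienoate | COC(=O)[C@H](CCC(=C)O[Si](C)(C)C(C)(C)C)/C(C)=C/CC(=O)C=C
A2 | alternative 1 | methyl trans-4-(tert-butyldimethylsilyloxy)-4,8a-dimethyl-6-oxodecahydronaphthalene-1-carboxylate (C1 ester axial) | COC(=O)[C@@H]1CC[C@@](C)(O[Si](C)(C)C(C)(C)C)[C@H]2CC(=O)CC[C@]12C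
A3 | alternative 2 | (5S,6R)-2,6-dimethyl-5-(prop-1-en-2-yl)cyclohex-2-en-1-one (6-methylcarvone) | CC(=C)[C@H]1CC=C(C)C(=O)[C@@H]1C
A4 | alternative 2 | methyl vinyl ketone | CC(=O)C=C
A5 | alternative 2 | 4a,8-dimethyl-5-(prop-1-en-2-yl)-4,4a,5,6-tetrahydronaphthalen-2(3H)-one (C1 and C10 as in the target) | CC(=C)[C@H]1CC=C(C)C2=CC(=O)CC[C@]12C
A6 | alternative 3 | 7-methyl-4-(1-methyl-4-oxocyclohexa-2,5-dien-1-yl)-5-(2,4,6-trimethoxyphenyl)octanal (C4 and C5 as C1 and C9′ of the target) | CC(C)C[C@H](c1c(OC)cc(OC)cc1OC)[C@@H](CCC=O)C1(C)C=CC(=O)C=C1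
A7 | alternative 3 | trans-4a-methyl-4-[3-methyl-1-(2,4,6-trimethoxyphenyl)butyl]-3,4,4a,8a-tetrahydronaphthalene-1,7(2H,8H)-dione | CC(C)C[C@H](c1c(OC)cc(OC)cc1OC)[C@H]1CCC(=O)[C@H]2CC(=O)C=C[C@]12C
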